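With a small charge of Ja, as in the south-east run, the total of Jd, Je and Jh reads 92.1% at 1.04 d. With 20 mM of Ja, in the north and south-west runs, Jb is the limiting reagent and the total follows its charge.

| flask | Ja | Jb | remark | time | volume of the second phase over the first |
|---|---|---|---|---|---|
| north | 20 mM | 10 mM | run made earlier |  |  |
| south-west | 20 mM | 16 mM | run made earlier |  |  |
| south-east | 10 mM | 21 mM | run made earlier |  |  |
| flask | 20 mM | 21.0 mM |  | 4.0 d | 2.0 |

- north (time / d: Jd / %, Jh / %): 0.333: 18.1, 8.4; 0.500: 24.4, 14.7; 0.833: 31.9, 23.6; 1.04: 34.9, 27.5; 1.67: 39.1, 32.1; 2.50: 40.2, 33.0; 4.00: 38.3, 30.4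
- south-west (time / d: Jd / %, Jh / %): 0.208: 21.1, 7.8; 0.625: 44.9, 31.9; 1.04: 56.0, 45.8; 1.67: 64.1, 54.9; 2.50: 67.0, 58.3; 3.00: 68.0, 59.4; 4.00: 69.0, 58.2
- south-east (time / d: Jd / %, Jh / %): 0.333: 65.3, 35.2; 1.04: 92.1, 78.0; 1.67: 91.4, 76.6; 3.00: 89.4, 74.6; 4.00: 88.1, 71.9

(each reading ± 0.5 percentage points)

- Jd is meant together with its Je and Jh
- in the second phase: Jb, Je; everything else is in the first
- charges count per volume of the first phase; a concentration in a rate is the amount of a species over the volume of its own phase; every rate counts per litre of the first phase
- solid, in amounts per volume of the solution: Jh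
- the earlier runs hold the two phases in the same ratio of volumes as the flask asked about

- the Jd and Je and Jh together standing at 4.0 d, as a percentage of the Ja charged
- concentration of Jd in solution at 4.0 d, in percent of saturation

So count turnovers, and first ask which number you must know well.

| Number | If it is off |
|---|---|
| time | north's first reading, taken as first-order use of Jb, gives 1.35 /d, so 4.0 d is 5.40 lifetimes: a small error moves little |
| charges of Ja and Jb | the reach below moves in proportion to their ratio, Jb over Ja 1.05 in this flask |
| delivery, total formed per Jb charged | north reads 0.804, south-west 0.863: the choice moves the reach of this flask by 6.1 percentage points |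

Delivery is the number to get right. Take south-west's, the run nearer in Jb. The reach, delivery times Jb charged over Ja charged, is then 90.6% for this flask.

The forecast says 86% and 99% of saturation, holding that “crystals hold solution near saturation”. The reach stands above its yield.

The flask gives 84.2% and 96.1% of saturation.

    Jc ⇌ Jb, rate k1*([Jc] - [Jb]/K1) per volume of the first phase (partition coefficient = 2.40, kL = 0.370 /h)
    Ja + Jc → Jd (k = 190 /M/h)
    Jd ⇌ Je, rate k3*([Jd] - [Je]/K3) per volume of the first phase (partition coefficient = 1.90, kL = 0.0180 /h)
    Jd → Jf (k = 0.00860 /h)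
    Ja + Jd → Jg (k = 1.90 /M/h)
    Jh ⇌ Jd, rate k6*(cs6 - [Jd]) while solid is left; crystals form when [Jd] > cs6 (solubility = 0.570 mM, k = 0.270 /h)

The flask stands 6.4 points below its reach. Among the things taken away in simulated runs, the limit of solubility of Jd has the largest single effect on the total: the run without it gives 51.3% against 84.2%. For the neighbour charged with 80 mM of Ja, the reach is 22.6%. That flask gives 12.9%, with Jg at 24.7% and Jb down to 0.0792% of its own charge.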